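## Retrosynthetic overview

1. Target 40 is a 22-membered lactone (ring A: C1–C21 plus the lactone oxygen) with a C22–C30 tetraene arm. The last operations are a C23–C24 Stille coupling with iodotriene 31 and desilylation.
2. Ring A is closed by the C17–C18 bond. C17 is a secondary carbinol held inside ring A between the (E)-C18=C19 alkene and the C16 methylene, i.e. an (E)-allylic alcohol. This is the retron of a syn-hydrometalated terminal alkyne (C18≡C19 on C20) adding to a C17 formyl group, so one operation on acyclic ynal 35 should make the ring, the alkene geometry and the C17 stereocentre.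
3. Ynal 35 comes from the Yamaguchi ester of C1–C17 acid 20 with C18–C23 alkynol 24 (C20/C21 set by anti-selective propargylation of stannyl enal 13).
4. Acid 20 comes from a Stille union of C1–C7 vinylstannane 18 (C5 by Ti(Oi-Pr)4/BINOL-catalysed vinylogous aldol, C3 by anti reduction) with C8–C17 allylic chloride 11 (C14=C15 by Johnson–Claisen, C11 by asymmetric allylation).
5. Ring order: there is one ring only; it is formed in step 21, after every stereocentre except C17 is in place.

Key step: step 21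

Remark: locants C1–C30 are those of the target (C1 lactone carbonyl, C21 ring carbon bearing the lactone oxygen, C22–C30 side chain). The target is taken as 3S,5S,6E,11S,14E,17S,18E,20R,21S,22E,24Z,26Z, as read from the given SMILES. Compounds 1, 12, 14, 21, 29 and both enantiomers of BINOL and MIB are taken as catalogue compounds.

## Route

Step 1
Reactants: 1 3-[(tert-butyldimethylsilyl)oxy]propanal; 2 vinylmagnesium bromide
Product: 3 rac-5-[(tert-butyldimethylsilyl)oxy]pent-1-en-3-ol
Conditions: CH2=CHMgBr, THF, −78 to 0 °C; then H2O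
Reagents that add atoms: none
Why: Grignard 1,2-addition to the aldehyde; the new carbinol centre is racemic, which is harmless because it is destroyed in step 2.

Step 2
Reactants: 3 rac-5-[(tert-butyldimethylsilyl)oxy]pent-1-en-3-ol; 4 triethyl orthoacetate
Product: 6 ethyl (4E)-7-[(tert-butyldimethylsilyl)oxy]hept-4-enoate, via ketene acetal 5 (not isolated)
Conditions: MeC(OEt)3 (5 equiv), EtCO2H (cat.), 140 °C, EtOH distilled off
Reagents that add atoms: none
Why: Johnson–Claisen rearrangement, in which the mixed ketene acetal rearranges through a chair transition state with the silyloxyethyl group equatorial, so the (E)-C14=C15 bond and the two-carbon ester arm should be set together.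

Step 3
Reactants: 6 ethyl (4E)-7-[(tert-butyldimethylsilyl)oxy]hept-4-enoate
Product: 7 (4E)-7-[(tert-butyldimethylsilyl)oxy]hept-4-enal
Conditions: i-Bu2AlH (1.05 equiv), CH2Cl2, −78 °C; then aqueous potassium sodium tartrate
Reagents that add atoms: none
Why: Partial ester reduction, which at −78 °C should stop at the aluminium hemiacetal that collapses to the aldehyde (C11) only on work-up.

Step 4
Reactants: 8 3-chloro-2-(chloromethyl)prop-1-ene
Product: 9 tributyl[2-(chloromethyl)prop-2-en-1-yl]stannane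
Conditions: Bu3SnH, LiN(i-Pr)2, THF, 0 °C; then 8 (3 equiv), −78 °C to rt
Reagents that add atoms: tributyltin hydride `CCCC[SnH](CCCC)CCCC`
Why: LiN(i-Pr)2 deprotonates Bu3SnH to tributylstannyllithium, which displaces one allylic chloride by SN2 substitution, with a threefold excess of the cheap dichloride to suppress double substitution.

Step 5
Reactants: 7 (4E)-7-[(tert-butyldimethylsilyl)oxy]hept-4-enal; 9 tributyl[2-(chloromethyl)prop-2-en-1-yl]stannane
Product: 10 (4S,7E)-10-[(tert-butyldimethylsilyl)oxy]-2-(chloromethyl)deca-1,7-dien-4-ol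
Conditions: (R)-BINOL (20 mol%), Ti(Oi-Pr)4 (10 mol%), 4 Å MS, CH2Cl2, −20 °C; then aqueous NaHCO3
Reagents that add atoms: none
Why: Keck asymmetric allylation, in which the catalyst formed from (R)-BINOL and Ti(Oi-Pr)4 activates the aldehyde and the allylstannane should attack its Re face in an open SE2′ transition state, giving the 11S alcohol while the allylic chloride is carried through untouched.

Step 6
Reactants: 10 (4S,7E)-10-[(tert-butyldimethylsilyl)oxy]-2-(chloromethyl)deca-1,7-dien-4-ol
Product: 11 (4S,7E)-4,10-bis[(tert-butyldimethylsilyl)oxy]-2-(chloromethyl)deca-1,7-diene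
Conditions: TBSOTf, 2,6-lutidine, CH2Cl2, −78 °C
Reagents that add atoms: tert-butyldimethylsilyl triflate `CC(C)(C)[Si](C)(C)OS(=O)(=O)C(F)(F)F`
Why: Silylation with the triflate and a non-nucleophilic base, chosen so that the allylic chloride is not alkylated as it could be by imidazole.

Step 7
Reactants: 12 (2E)-3-(tributylstannyl)prop-2-en-1-ol
Product: 13 (2E)-3-(tributylstannyl)prop-2-enal
Conditions: MnO2 (excess), CH2Cl2, rt
Reagents that add atoms: none
Why: Allylic oxidation with MnO2, which should give the enal without touching the C–Sn bond or the alkene geometry.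

Step 8
Reactants: 13 (2E)-3-(tributylstannyl)prop-2-enal; 14 1-methoxy-1,3-bis(trimethylsilyloxy)buta-1,3-diene
Product: 16 methyl (5S,6E)-5-hydroxy-3-oxo-7-(tributylstannyl)hept-6-enoate, via bis-silylated aldol adduct 15 (not isolated)
Conditions: Ti(Oi-Pr)4 (10 mol%), (S)-BINOL (10 mol%), 4 Å MS, THF, −78 °C to rt; then PPTS, MeOH, 0 °C
Reagents that add atoms: none
Why: Catalytic asymmetric vinylogous Mukaiyama aldol reaction at the terminal carbon of the dienolate, in which the catalyst formed from (S)-BINOL and Ti(Oi-Pr)4 should direct attack to the Si face of the enal (the same sense as in the Ti(Oi-Pr)4/BINOL-catalysed allylation) and so set 5S, after which mild methanolysis frees the δ-hydroxy-β-keto ester.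

Step 9
Reactants: 16 methyl (5S,6E)-5-hydroxy-3-oxo-7-(tributylstannyl)hept-6-enoate
Product: 17 methyl (3S,5S,6E)-3,5-dihydroxy-7-(tributylstannyl)hept-6-enoate
Conditions: Me4NBH(OAc)3, MeCN/AcOH (1:1), −30 °C
Reagents that add atoms: none
Why: Evans–Saksena reduction, in which the C5 hydroxyl binds the triacetoxyborohydride and delivers hydride intramolecularly through a chair transition state, which should give the 3,5-anti diol (3S).

Step 10
Reactants: 17 methyl (3S,5S,6E)-3,5-dihydroxy-7-(tributylstannyl)hept-6-enoate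
Product: 18 methyl (3S,5S,6E)-3,5-bis[(tert-butyldimethylsilyl)oxy]-7-(tributylstannyl)hept-6-enoate
Conditions: TBSOTf (2.5 equiv), 2,6-lutidine (4 equiv), CH2Cl2, −78 °C
Reagents that add atoms: tert-butyldimethylsilyl triflate `CC(C)(C)[Si](C)(C)OS(=O)(=O)C(F)(F)F`
Why: Standard bis-silylation at low temperature with excess base, conditions under which the vinylstannane should not be protonated.

Step 11
Reactants: 18 methyl (3S,5S,6E)-3,5-bis[(tert-butyldimethylsilyl)oxy]-7-(tributylstannyl)hept-6-enoate; 11 (4S,7E)-4,10-bis[(tert-butyldimethylsilyl)oxy]-2-(chloromethyl)deca-1,7-diene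
Product: 19 methyl (3S,5S,6E,11S,14E)-3,5,11,17-tetrakis[(tert-butyldimethylsilyl)oxy]-9-methylideneheptadeca-6,14-dienoate
Conditions: Pd2(dba)3 (5 mol%), AsPh3 (20 mol%), THF, 55 °C
Reagents that add atoms: none
Why: Stille coupling of an allylic chloride with a vinylstannane through a π-allylpalladium intermediate whose two termini are equivalent CH2 groups, so only the skipped C6=C7/C9-methylidene diene can form and the (E)-geometry of the stannane should be retained.

Step 12
Reactants: 19 methyl (3S,5S,6E,11S,14E)-3,5,11,17-tetrakis[(tert-butyldimethylsilyl)oxy]-9-methylideneheptadeca-6,14-dienoate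
Product: 20 (3S,5S,6E,11S,14E)-3,5,11,17-tetrakis[(tert-butyldimethylsilyl)oxy]-9-methylideneheptadeca-6,14-dienoic acid
Conditions: Me3SnOH (5 equiv), ClCH2CH2Cl, 80 °C; then 0.05 M HCl wash
Reagents that add atoms: trimethyltin hydroxide `C[Sn](C)(C)O`
Why: Methyl ester cleavage by trimethyltin hydroxide under near-neutral conditions, which should avoid β-elimination of the C3 silyloxy group.

Step 13
Reactants: 21 (2S)-but-3-yn-2-ol
Product: 22 (2S)-but-3-yn-2-yl methanesulfonate
Conditions: MsCl, Et3N, CH2Cl2, −78 to 0 °C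
Reagents that add atoms: methanesulfonyl chloride `CS(=O)(=O)Cl`
Why: O-Sulfonylation, which does not touch the C–O bond and so keeps the configuration.

Step 14
Reactants: 22 (2S)-but-3-yn-2-yl methanesulfonate; 13 (2E)-3-(tributylstannyl)prop-2-enal
Product: 24 (1E,3R,4R)-4-methyl-1-(tributylstannyl)hex-1-en-5-yn-3-ol, via allenylzinc 23 (not isolated)
Conditions: Pd(OAc)2 (5 mol%), PPh3 (5 mol%), Et2Zn (3 equiv), THF, −78 to −20 °C; then H2O
Reagents that add atoms: none
Why: Marshall propargylation, in which zerovalent palladium ionises the mesylate by anti SN2′ attack, exchange with Et2Zn (much faster at −20 °C than any Stille reaction of the vinylstannane) gives the axially chiral allenylzinc 23, and 23 adds to the enal through a cyclic SE2′ chair transition state with the aldehyde substituent equatorial, so the new bond should form opposite to the departed mesylate (20R) with the 20,21-anti relationship of the target (C21 is labelled R here only because tin raises the CIP rank of C22).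

Step 15
Reactants: 25 but-2-yn-1-ol
Product: 27 (2Z)-3-iodobut-2-en-1-ol, via cyclic vinylaluminate 26 (not isolated)
Conditions: NaAlH2(OCH2CH2OMe)2 (Red-Al), THF, 0 °C to rt; then I2, −78 °C
Reagents that add atoms: iodine `[I][I]`
Why: Hydroxyl-directed trans-hydroalumination, which places aluminium on C3 cis to the CH2O group in the cyclic aluminate 26, so iodinolysis with retention should give the (Z)-iodide.

Step 16
Reactants: 27 (2Z)-3-iodobut-2-en-1-ol
Product: 28 (2Z)-3-iodobut-2-enal
Conditions: MnO2 (excess), CH2Cl2, rt, dark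
Reagents that add atoms: none
Why: Neutral allylic oxidation with MnO2, which should preserve the (Z)-geometry of the β-iodo enal.

Step 17
Reactants: 29 (but-3-en-1-yl)triphenylphosphonium bromide; 28 (2Z)-3-iodobut-2-enal
Product: 31 (2Z,4Z)-2-iodoocta-2,4,7-triene, via phosphorus ylide 30 (not isolated)
Conditions: NaN(SiMe3)2, THF, −78 °C; then 28, −78 to 0 °C
Reagents that add atoms: none
Why: Salt-free Wittig reaction of a non-stabilised ylide, which under kinetic control through the cis-oxaphosphetane should give the (Z)-C26=C27 alkene.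

Step 18
Reactants: 20 (3S,5S,6E,11S,14E)-3,5,11,17-tetrakis[(tert-butyldimethylsilyl)oxy]-9-methylideneheptadeca-6,14-dienoic acid; 24 (1E,3R,4R)-4-methyl-1-(tributylstannyl)hex-1-en-5-yn-3-ol
Product: 33 seco ester (C21 ester of 20 with 24; four TBS ethers), via mixed anhydride 32 (not isolated)
Conditions: 2,4,6-Cl3C6H2COCl, Et3N, toluene, rt; then 24, DMAP, toluene, rt
Reagents that add atoms: none
Why: Yamaguchi esterification, in which DMAP attacks the mixed anhydride 32 at the less hindered aliphatic carbonyl and the acylpyridinium should acylate the hindered C21 hydroxyl without touching its stereocentre.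

Step 19
Reactants: 33 seco ester (four TBS ethers)
Product: 34 seco ester C17 primary alcohol (3,5,11-tris-TBS ether)
Conditions: HF·pyridine, pyridine, THF, 0 °C
Reagents that add atoms: none
Why: Selective desilylation, since the primary silyl ether is far less hindered than the three secondary ones and buffered HF·pyridine at 0 °C should be too weakly acidic to protodestannylate the vinylstannane.

Step 20
Reactants: 34 seco ester C17 primary alcohol
Product: 35 seco ynal (C17 aldehyde; C18≡C19 terminal alkyne)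
Conditions: Dess–Martin periodinane, NaHCO3, CH2Cl2, 0 °C; used at once
Reagents that add atoms: none
Why: Buffered Dess–Martin oxidation, which is neutral and fast, so the β,γ-unsaturated aldehyde should form without migration of the C14=C15 bond into conjugation.

Step 21
Reactants: 35 seco ynal
Product: 38 macrolactone vinylstannane (17S-alcohol; 3,5,11-tris-TBS ether), via alkenylborane 36 (not isolated), via alkenylzinc 37 (not isolated)
Conditions: Cy2BH (1.1 equiv, freshly prepared), toluene, 0 °C to rt, 1 h; then syringe-pump addition over 8 h to Et2Zn (1.5 equiv), (2R)-(+)-3-exo-morpholinoisoborneol [(+)-MIB, 10 mol%], toluene, −10 °C (final 2 mM); then H2O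
Reagents that add atoms: none
Why: Cy2BH adds syn and anti-Markovnikov to the only terminal alkyne (C18≡C19), which is far more reactive toward this hindered borane than the 1,2-disubstituted, 1,1-disubstituted and stannyl-substituted alkenes or the formyl group, to give the (E)-alkenylborane 36, and boron-to-zinc exchange with Et2Zn then gives the (E)-alkenyl(ethyl)zinc 37 with retention of geometry. The zinc aminoalkoxide formed from (+)-MIB binds 37 and the C17 aldehyde and transfers the alkenyl group (an sp2 carbon migrates in preference to ethyl) to the carbonyl carbon, forming C17–C18. The closest known reaction type is the Oppolzer macrocyclisation of ω-alkynals (hydroboration, transmetalation to zinc, amino-alcohol-catalysed addition), which has closed carbocycles and macrolactones as (E)-allylic alcohols with high enantio- or diastereocontrol. The 22-membered ring A closes by exo attack on the C17=O group (22-exo-trig), with the new (E)-C18=C19 bond endocyclic. The new C17 stereocentre is catalyst-controlled: (+)-MIB, the mirror image of the ligand that directs organozinc additions to the Si face of aldehydes, should direct the alkenyl group to the Re face and so give 17S, while the nearest stereocentre (C20) is 1,4-related across the alkene and should exert little bias. The step needs chemoselective hydroboration (secured by the unique terminal alkyne and a stoichiometric hindered borane at 0 °C), cyclisation over oligomerisation (secured by slow addition, which keeps 37 at millimolar concentration) and survival of the β,γ-unsaturated aldehyde (secured by the weakly basic, ligand-accelerated addition at −10 °C).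

Step 22
Reactants: 38 macrolactone vinylstannane; 31 (2Z,4Z)-2-iodoocta-2,4,7-triene
Product: 39 3,5,11-tris-TBS ether of the target
Conditions: Pd2(dba)3 (10 mol%), AsPh3 (40 mol%), NMP, rt, dark
Reagents that add atoms: none
Why: Stille coupling under ligand-accelerated conditions at room temperature, which should join C23 to C24 with retention of both alkene geometries and tolerate the free C17 hydroxyl and the allylic lactone.

Step 23
Reactants: 39 3,5,11-tris-TBS ether of the target
Product: 40 CNP0297533.1 (target)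
Conditions: HF·pyridine, pyridine, THF, 0 °C to rt
Reagents that add atoms: none
Why: Global desilylation with buffered HF·pyridine, which should remove the three secondary silyl ethers without acid-catalysed allylic transposition or isomerisation of the skipped polyene.

## Compound list

1 | 3-[(tert-butyldimethylsilyl)oxy]propanal | `O=CCCO[Si](C)(C)C(C)(C)C` | starting material
2 | vinylmagnesium bromide | `C=C[Mg]Br` | starting material
3 | rac-5-[(tert-butyldimethylsilyl)oxy]pent-1-en-3-ol | `C=CC(O)CCO[Si](C)(C)C(C)(C)C` | intermediate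
4 | triethyl orthoacetate | `CCOC(C)(OCC)OCC` | starting material
5 | 1-ethoxyvinyl ether of 3 (mixed ketene acetal) | `C=C(OCC)OC(C=C)CCO[Si](C)(C)C(C)(C)C` | intermediate (not isolated)
6 | ethyl (4E)-7-[(tert-butyldimethylsilyl)oxy]hept-4-enoate | `CCOC(=O)CC/C=C/CCO[Si](C)(C)C(C)(C)C` | intermediate
7 | (4E)-7-[(tert-butyldimethylsilyl)oxy]hept-4-enal | `O=CCC/C=C/CCO[Si](C)(C)C(C)(C)C` | intermediate
8 | 3-chloro-2-(chloromethyl)prop-1-ene | `C=C(CCl)CCl` | starting material
9 | tributyl[2-(chloromethyl)prop-2-en-1-yl]stannane | `C=C(CCl)C[Sn](CCCC)(CCCC)CCCC` | intermediate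
10 | (4S,7E)-10-[(tert-butyldimethylsilyl)oxy]-2-(chloromethyl)deca-1,7-dien-4-ol | `C=C(CCl)C[C@@H](O)CC/C=C/CCO[Si](C)(C)C(C)(C)C` | intermediate
11 | (4S,7E)-4,10-bis[(tert-butyldimethylsilyl)oxy]-2-(chloromethyl)deca-1,7-diene | `C=C(CCl)C[C@@H](O[Si](C)(C)C(C)(C)C)CC/C=C/CCO[Si](C)(C)C(C)(C)C` | intermediate
12 | (2E)-3-(tributylstannyl)prop-2-en-1-ol | `OC/C=C/[Sn](CCCC)(CCCC)CCCC` | starting material
13 | (2E)-3-(tributylstannyl)prop-2-enal | `O=C/C=C/[Sn](CCCC)(CCCC)CCCC` | intermediate
14 | 1-methoxy-1,3-bis(trimethylsilyloxy)buta-1,3-diene | `COC(O[Si](C)(C)C)=CC(=C)O[Si](C)(C)C` | starting material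
15 | methyl (5S,6E)-3,5-bis(trimethylsilyloxy)-7-(tributylstannyl)hepta-2,6-dienoate (enol ether geometry not defined) | `COC(=O)C=C(O[Si](C)(C)C)C[C@H](O[Si](C)(C)C)/C=C/[Sn](CCCC)(CCCC)CCCC` | intermediate (not isolated)
16 | methyl (5S,6E)-5-hydroxy-3-oxo-7-(tributylstannyl)hept-6-enoate | `COC(=O)CC(=O)C[C@H](O)/C=C/[Sn](CCCC)(CCCC)CCCC` | intermediate
17 | methyl (3S,5S,6E)-3,5-dihydroxy-7-(tributylstannyl)hept-6-enoate | `COC(=O)C[C@@H](O)C[C@H](O)/C=C/[Sn](CCCC)(CCCC)CCCC` | intermediate
18 | methyl (3S,5S,6E)-3,5-bis[(tert-butyldimethylsilyl)oxy]-7-(tributylstannyl)hept-6-enoate | `COC(=O)C[C@@H](O[Si](C)(C)C(C)(C)C)C[C@H](O[Si](C)(C)C(C)(C)C)/C=C/[Sn](CCCC)(CCCC)CCCC` | intermediate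
19 | methyl (3S,5S,6E,11S,14E)-3,5,11,17-tetrakis[(tert-butyldimethylsilyl)oxy]-9-methylideneheptadeca-6,14-dienoate | `COC(=O)C[C@@H](O[Si](C)(C)C(C)(C)C)C[C@H](O[Si](C)(C)C(C)(C)C)/C=C/CC(=C)C[C@@H](O[Si](C)(C)C(C)(C)C)CC/C=C/CCO[Si](C)(C)C(C)(C)C` | intermediate
20 | (3S,5S,6E,11S,14E)-3,5,11,17-tetrakis[(tert-butyldimethylsilyl)oxy]-9-methylideneheptadeca-6,14-dienoic acid | `OC(=O)C[C@@H](O[Si](C)(C)C(C)(C)C)C[C@H](O[Si](C)(C)C(C)(C)C)/C=C/CC(=C)C[C@@H](O[Si](C)(C)C(C)(C)C)CC/C=C/CCO[Si](C)(C)C(C)(C)C` | intermediate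
21 | (2S)-but-3-yn-2-ol | `C#C[C@H](C)O` | starting material
22 | (2S)-but-3-yn-2-yl methanesulfonate | `C#C[C@H](C)OS(C)(=O)=O` | intermediate
23 | (aR)-buta-1,2-dien-1-yl(ethyl)zinc | `CC[Zn]C([H])=[C@]=C([H])C` | intermediate (not isolated)
24 | (1E,3R,4R)-4-methyl-1-(tributylstannyl)hex-1-en-5-yn-3-ol (20,21-anti) | `CCCC[Sn](CCCC)(CCCC)/C=C/[C@H](O)[C@H](C)C#C` | intermediate
25 | but-2-yn-1-ol | `CC#CCO` | starting material
26 | sodium 2,2-bis(2-methoxyethoxy)-3-methyl-2,5-dihydro-1,2-oxaaluminol-2-uide | `CC1=CCO[Al-]1(OCCOC)OCCOC.[Na+]` | intermediate (not isolated)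
27 | (2Z)-3-iodobut-2-en-1-ol | `C/C(I)=C/CO` | intermediate
28 | (2Z)-3-iodobut-2-enal | `C/C(I)=C/C=O` | intermediate
29 | (but-3-en-1-yl)triphenylphosphonium bromide | `C=CCC[P+](c1ccccc1)(c1ccccc1)c1ccccc1.[Br-]` | starting material
30 | but-3-en-1-ylidene(triphenyl)phosphorane | `C=CCC=P(c1ccccc1)(c1ccccc1)c1ccccc1` | intermediate (not isolated)
31 | (2Z,4Z)-2-iodoocta-2,4,7-triene | `C/C(I)=C/C=C\CC=C` | intermediate
32 | mixed anhydride of 20 with 2,4,6-trichlorobenzoic acid | `Clc1cc(Cl)c(C(=O)OC(=O)C[C@@H](O[Si](C)(C)C(C)(C)C)C[C@H](O[Si](C)(C)C(C)(C)C)/C=C/CC(=C)C[C@@H](O[Si](C)(C)C(C)(C)C)CC/C=C/CCO[Si](C)(C)C(C)(C)C)c(Cl)c1` | intermediate (not isolated)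
33 | (1E,3R,4R)-4-methyl-1-(tributylstannyl)hex-1-en-5-yn-3-yl (3S,5S,6E,11S,14E)-3,5,11,17-tetrakis[(tert-butyldimethylsilyl)oxy]-9-methylideneheptadeca-6,14-dienoate | `CCCC[Sn](CCCC)(CCCC)/C=C/[C@H](OC(=O)C[C@@H](O[Si](C)(C)C(C)(C)C)C[C@H](O[Si](C)(C)C(C)(C)C)/C=C/CC(=C)C[C@@H](O[Si](C)(C)C(C)(C)C)CC/C=C/CCO[Si](C)(C)C(C)(C)C)[C@H](C)C#C` | intermediate
34 | (1E,3R,4R)-4-methyl-1-(tributylstannyl)hex-1-en-5-yn-3-yl (3S,5S,6E,11S,14E)-3,5,11-tris[(tert-butyldimethylsilyl)oxy]-17-hydroxy-9-methylideneheptadeca-6,14-dienoate | `CCCC[Sn](CCCC)(CCCC)/C=C/[C@H](OC(=O)C[C@@H](O[Si](C)(C)C(C)(C)C)C[C@H](O[Si](C)(C)C(C)(C)C)/C=C/CC(=C)C[C@@H](O[Si](C)(C)C(C)(C)C)CC/C=C/CCO)[C@H](C)C#C` | intermediate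
35 | (1E,3R,4R)-4-methyl-1-(tributylstannyl)hex-1-en-5-yn-3-yl (3S,5S,6E,11S,14E)-3,5,11-tris[(tert-butyldimethylsilyl)oxy]-9-methylidene-17-oxoheptadeca-6,14-dienoate | `CCCC[Sn](CCCC)(CCCC)/C=C/[C@H](OC(=O)C[C@@H](O[Si](C)(C)C(C)(C)C)C[C@H](O[Si](C)(C)C(C)(C)C)/C=C/CC(=C)C[C@@H](O[Si](C)(C)C(C)(C)C)CC/C=C/CC=O)[C@H](C)C#C` | intermediate
36 | C18 (E)-alkenyl(dicyclohexyl)borane derived from 35 | `CCCC[Sn](CCCC)(CCCC)/C=C/[C@H](OC(=O)C[C@@H](O[Si](C)(C)C(C)(C)C)C[C@H](O[Si](C)(C)C(C)(C)C)/C=C/CC(=C)C[C@@H](O[Si](C)(C)C(C)(C)C)CC/C=C/CC=O)[C@H](C)/C=C/B(C1CCCCC1)C1CCCCC1` | intermediate (not isolated)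
37 | C18 (E)-alkenyl(ethyl)zinc derived from 36 | `CCCC[Sn](CCCC)(CCCC)/C=C/[C@H](OC(=O)C[C@@H](O[Si](C)(C)C(C)(C)C)C[C@H](O[Si](C)(C)C(C)(C)C)/C=C/CC(=C)C[C@@H](O[Si](C)(C)C(C)(C)C)CC/C=C/CC=O)[C@H](C)/C=C/[Zn]CC` | intermediate (not isolated)
38 | 22-membered lactone, target locants 3S,5S,6E,11S,14E,17S,18E,20R,21R (21R by CIP because of tin; same spatial arrangement as in 40): 3,5,11-tris[(tert-butyldimethylsilyl)oxy]-17-hydroxy-20-methyl-9-methylidene-21-[(E)-2-(tributylstannyl)ethenyl]henicosa-6,14,18-trien-21-olide | `CCCC[Sn](CCCC)(CCCC)/C=C/[C@@H]1OC(=O)C[C@@H](O[Si](C)(C)C(C)(C)C)C[C@H](O[Si](C)(C)C(C)(C)C)/C=C/CC(=C)C[C@@H](O[Si](C)(C)C(C)(C)C)CC/C=C/C[C@H](O)/C=C/[C@H]1C` | intermediate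
39 | 3,5,11-tris(tert-butyldimethylsilyl) ether of 40 | `C=CC\C=C/C=C(C)\C=C\[C@@H]1OC(=O)C[C@@H](O[Si](C)(C)C(C)(C)C)C[C@H](O[Si](C)(C)C(C)(C)C)/C=C/CC(=C)C[C@@H](O[Si](C)(C)C(C)(C)C)CC/C=C/C[C@H](O)/C=C/[C@H]1C` | intermediate
40 | CNP0297533.1: (3S,5S,6E,11S,14E,17S,18E,20R,21S)-3,5,11,17-tetrahydroxy-20-methyl-9-methylidene-21-[(1E,3Z,5Z)-3-methylnona-1,3,5,8-tetraen-1-yl]henicosa-6,14,18-trien-21-olide | `C=CC\C=C/C=C(C)\C=C\[C@@H]1OC(=O)C[C@@H](O)C[C@H](O)/C=C/CC(=C)C[C@@H](O)CC/C=C/C[C@H](O)/C=C/[C@H]1C` | target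

## Step count and risks

Total steps: 23. Longest linear sequence: 13 steps (1, 2, 3, 5, 6, 11, 12, 18, 19, 20, 21, 22, 23).

Step 21 (key macrocyclisation). What may go wrong: the borane may also hydroborate the C9 methylidene or reduce the formyl group; the basic zinc species may shift the C14=C15 bond into conjugation or start aldol oligomerisation before the ring closes; facial control at C17 may be eroded in the macrocyclic transition state. Fallback (sets out from 33, comes back at 39): Stille coupling of 33 with 31 (Pd2(dba)3, AsPh3, NMP, rt) would give the complete-side-chain alkyne seco ester F1. Palladium-catalysed hydrostannation of its terminal alkyne (Bu3SnH, PdCl2(PPh3)2, THF, 0 °C) would give the C18 (E)-vinylstannane F2. N-Iodosuccinimide (MeCN, 0 °C, dark) would give the C18 (E)-vinyl iodide F3. HF·pyridine/pyridine would give the C17 alcohol F4, and Dess–Martin oxidation the iodo aldehyde F5. Nozaki–Hiyama–Kishi ring closure of F5 (CrCl2, cat. NiCl2, DMSO/THF, high dilution, with a chiral sulfonamide ligand on chromium to steer the C17 face) would form the same C17–C18 bond under neutral conditions and deliver 39, so that only step 23 remains.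

Step 8 (vinylogous aldol). What may go wrong: poor facial selectivity of the catalyst from Ti(Oi-Pr)4 and (S)-BINOL with this stannyl enal, or protodestannylation during cleavage of the silyl groups. Fallback (sets out from 13, comes back at 16): the doubly deprotonated (S)-2-hydroxy-1,2,2-triphenylethyl acetate (LiN(i-Pr)2, then MgBr2, THF, −115 °C) would add to 13 under auxiliary control to give the (3S)-β-hydroxy ester F6. K2CO3/MeOH would transesterify it to the methyl ester F7. Cross-Claisen condensation of F7 with excess lithium enolate of methyl acetate (THF, −78 to −40 °C) would give 16.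

Step 23 (global desilylation). What may go wrong: slow cleavage of the hindered C3 and C11 ethers forces long exposure, during which acid-promoted allylic transposition at C5 or C17 or Z-to-E isomerisation of the polyene can occur. Fallback (sets out from 38, comes back at 40): the order of the last two steps would be reversed. Desilylation of 38 with Bu4NF/AcOH in THF, a fluoride source that the vinylstannane tolerates, would give the tetraol stannane F8. Stille coupling of F8 with 31 (Pd2(dba)3, AsPh3, NMP, rt) would then form 40 as the last step under neutral conditions, so that the complete polyene never meets fluoride or acid.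

## Further compounds

F1 | step 21 | seco ester with complete side chain: ester of acid 20 with (3R,4S,5E,7Z,9Z)-3,7-dimethyltrideca-5,7,9,12-tetraen-1-yn-4-ol (terminal alkyne, four TBS ethers; target locants 20R,21S) | `C=CC\C=C/C=C(C)\C=C\[C@H](OC(=O)C[C@@H](O[Si](C)(C)C(C)(C)C)C[C@H](O[Si](C)(C)C(C)(C)C)/C=C/CC(=C)C[C@@H](O[Si](C)(C)C(C)(C)C)CC/C=C/CCO[Si](C)(C)C(C)(C)C)[C@H](C)C#C`
F2 | step 21 | C18 (E)-tributylstannylalkene from F1 | `C=CC\C=C/C=C(C)\C=C\[C@H](OC(=O)C[C@@H](O[Si](C)(C)C(C)(C)C)C[C@H](O[Si](C)(C)C(C)(C)C)/C=C/CC(=C)C[C@@H](O[Si](C)(C)C(C)(C)C)CC/C=C/CCO[Si](C)(C)C(C)(C)C)[C@H](C)/C=C/[Sn](CCCC)(CCCC)CCCC`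
F3 | step 21 | C18 (E)-vinyl iodide from F2 | `C=CC\C=C/C=C(C)\C=C\[C@H](OC(=O)C[C@@H](O[Si](C)(C)C(C)(C)C)C[C@H](O[Si](C)(C)C(C)(C)C)/C=C/CC(=C)C[C@@H](O[Si](C)(C)C(C)(C)C)CC/C=C/CCO[Si](C)(C)C(C)(C)C)[C@H](C)/C=C/I`
F4 | step 21 | C17 primary alcohol of F3 (3,5,11-tris-TBS ether) | `C=CC\C=C/C=C(C)\C=C\[C@H](OC(=O)C[C@@H](O[Si](C)(C)C(C)(C)C)C[C@H](O[Si](C)(C)C(C)(C)C)/C=C/CC(=C)C[C@@H](O[Si](C)(C)C(C)(C)C)CC/C=C/CCO)[C@H](C)/C=C/I`
F5 | step 21 | C17 aldehyde of F4 (iodo aldehyde) | `C=CC\C=C/C=C(C)\C=C\[C@H](OC(=O)C[C@@H](O[Si](C)(C)C(C)(C)C)C[C@H](O[Si](C)(C)C(C)(C)C)/C=C/CC(=C)C[C@@H](O[Si](C)(C)C(C)(C)C)CC/C=C/CC=O)[C@H](C)/C=C/I`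
F6 | step 8 | (1S)-2-hydroxy-1,2,2-triphenylethyl (3S,4E)-3-hydroxy-5-(tributylstannyl)pent-4-enoate | `CCCC[Sn](CCCC)(CCCC)/C=C/[C@@H](O)CC(=O)O[C@@H](c1ccccc1)C(O)(c1ccccc1)c1ccccc1`
F7 | step 8 | methyl (3S,4E)-3-hydroxy-5-(tributylstannyl)pent-4-enoate | `COC(=O)C[C@H](O)/C=C/[Sn](CCCC)(CCCC)CCCC`
F8 | step 23 | 3,5,11,17-tetrahydroxy macrolactone vinylstannane (38 without silyl groups) | `CCCC[Sn](CCCC)(CCCC)/C=C/[C@@H]1OC(=O)C[C@@H](O)C[C@H](O)/C=C/CC(=C)C[C@@H](O)CC/C=C/C[C@H](O)/C=C/[C@H]1C`
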